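Ring A (cyclohexene: C1 carries the diketone arm, C2 aryl ring B, C6 the 3,4-dimethoxyphenyl ring C) is cut at C1–C6 and C4=C5. Its two-carbon unit C5–C6, with ring C on C6, lies between the nucleophilic carbon C1 and the alkene carbon C4, and so maps onto a β-aryl vinylphosphonium salt. In one operation the sodium malonate of an enantiopure aldehyde adds through C1 to C6 of the salt and the ylide born at C5 olefinates the aldehyde C4, closing ring A and setting C6. The precursor is dimethyl 2-[(1S)-1-aryl-3-oxopropyl]malonate (phenol as MOM ether; C2 from iminium catalysis), used with (E)-(3,4-dimethoxystyryl)triphenylphosphonium bromide.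

Key step: step 5

Remarks on the chemistry:
- Ring A is numbered C1 (acyl-bearing), C2 (ring B), C3 (CH2), C4=C5, C6 (ring C) throughout the text; systematic names carry their own locants.
- The β-diketone of 19 and 20 is written as its chelated enol; keto and enol forms interconvert and count as one compound.
- The (R)-configured prolinol catalyst is assigned to the (S)-aldehyde 4 from the usual shielding model of the E-iminium ion.
- Methyl esters are kept because they are the smallest esters at the congested C1; both phenols carry the same MOM group so that one acid step frees them.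

Step 1
Reactants: 1 coniferaldehyde
Product: 2 (E)-3-[3-methoxy-4-(methoxymethoxy)phenyl]prop-2-enal
Conditions: MOMCl, iPr2NEt, CH2Cl2, 0 °C → rt
Reagents that add atoms: chloromethyl methyl ether, COCCl
Why: O-alkylation of the phenol (MOM ether formation), the only acidic site, should leave the enal untouched.

Step 2
Reactants: 2 (E)-3-[3-methoxy-4-(methoxymethoxy)phenyl]prop-2-enal; 3 dimethyl malonate
Product: 4 dimethyl 2-[(1S)-1-[3-methoxy-4-(methoxymethoxy)phenyl]-3-oxopropyl]propanedioate
Conditions: 3 (2 equiv), (R)-2-{bis[3,5-bis(trifluoromethyl)phenyl](trimethylsilyloxy)methyl}pyrrolidine (10 mol%), EtOH, 0 °C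
Reagents that add atoms: none
Why: Iminium-ion organocatalysis (diarylprolinol silyl ether-catalysed Michael addition of malonates to enals): the (R)-catalyst shields one face of the E-iminium ion of 2 with its Ar2C(OSiMe3) group, so malonate should add to the open face and set the (S)-configured benzylic centre, the future C2.

Step 3
Reactants: 5 (E)-3,4-dimethoxycinnamic acid
Product: 6 (E)-4-(2-bromoethenyl)-1,2-dimethoxybenzene
Conditions: NBS, LiOAc (10 mol%), MeCN–H2O (97:3), rt
Reagents that add atoms: N-bromosuccinimide, O=C1CCC(=O)N1Br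
Why: Catalytic Hunsdiecker-type bromodecarboxylation: bromonium formation on the electron-rich cinnamate and anti loss of CO2 should deliver the (E)-β-bromostyrene.

Step 4
Reactants: 6 (E)-4-(2-bromoethenyl)-1,2-dimethoxybenzene
Product: 7 (E)-[2-(3,4-dimethoxyphenyl)ethenyl]triphenylphosphonium bromide
Conditions: PPh3 (1.05 equiv), Pd(OAc)2 (2 mol%), toluene, 110 °C
Reagents that add atoms: triphenylphosphine, c1ccc(cc1)P(c1ccccc1)c1ccccc1
Why: Palladium-catalysed C–P coupling: oxidative addition of the alkenyl bromide to zerovalent palladium (formed from Pd(OAc)2 and PPh3) and P–C reductive elimination should give the alkenylphosphonium salt with the E geometry retained.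

Step 5
Reactants: 4 dimethyl 2-[(1S)-1-[3-methoxy-4-(methoxymethoxy)phenyl]-3-oxopropyl]propanedioate; 7 (E)-[2-(3,4-dimethoxyphenyl)ethenyl]triphenylphosphonium bromide
Product: 11 dimethyl (2S,6R)-2-(3,4-dimethoxyphenyl)-6-[3-methoxy-4-(methoxymethoxy)phenyl]cyclohex-3-ene-1,1-dicarboxylate, via sodium malonate enolate 8 (not isolated), via phosphonium ylide 9 (not isolated), via oxaphosphetane 10 (not isolated)
Conditions: NaH (1.0 equiv), THF, −30 °C; then 7 (1.2 equiv), DMF, −30 → 20 °C
Reagents that add atoms: none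
Why: Proposed new method: NaH removes the malonate proton of 4 (far more acidic than the aldehyde α-protons), carbanion 8 adds through C1 to the β-carbon C6 of 7 to give ylide 9 at C5, and this non-stabilised ylide attacks the tethered aldehyde C4 to give oxaphosphetane 10, which loses Ph3PO. The closest known reaction type is the annulation of carbonyl-bearing stabilised carbanions with unsubstituted vinyltriphenylphosphonium bromide (conjugate addition, then intramolecular Wittig reaction); a donor-substituted β-aryl salt is less electrophilic and has not been shown in this role. Ring A closes by intramolecular Wittig olefination, a 6-exo-trig attack of C5 on the C4 carbonyl followed by cycloreversion, so the C4=C5 alkene is necessarily cis. The new C6 centre is under substrate control from C2: addition to the salt should be reversible (the malonate is a good leaving group from 9), and ring closure is expected to drain the adduct that reaches a chair-like transition state with both aryl groups equatorial, giving the 2,6-cis diester. The step needs C-alkylation at C1 without retro-Michael cleavage or racemisation of 4, which the single equivalent of base, the acidity gap and the low temperature are meant to secure; the diastereoselectivity at C6 is the unproven point.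

Step 6
Reactants: 11 dimethyl (2S,6R)-2-(3,4-dimethoxyphenyl)-6-[3-methoxy-4-(methoxymethoxy)phenyl]cyclohex-3-ene-1,1-dicarboxylate
Product: 12 methyl (1RS,2R,6S)-2-(3,4-dimethoxyphenyl)-6-[3-methoxy-4-(methoxymethoxy)phenyl]cyclohex-3-ene-1-carboxylate (both C1 epimers)
Conditions: LiCl, H2O (2 equiv), DMSO, 150 °C
Reagents that add atoms: none
Why: Krapcho dealkoxycarbonylation: chloride demethylates one ester by SN2 attack, the carboxylate loses CO2 and the ester enolate is protonated, which should give both C1 epimers because protonation is not face-selective.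

Step 7
Reactants: 12 methyl (1RS,2R,6S)-2-(3,4-dimethoxyphenyl)-6-[3-methoxy-4-(methoxymethoxy)phenyl]cyclohex-3-ene-1-carboxylate
Product: 14 (1R,2R,6S)-2-(3,4-dimethoxyphenyl)-6-[3-methoxy-4-(methoxymethoxy)phenyl]cyclohex-3-ene-1-carboxylic acid (all-trans), via all-trans methyl ester 13 (not isolated)
Conditions: NaOMe (3 equiv), MeOH, 65 °C; then H2O, 65 °C; then 1 M HCl, 0 °C, to pH 3
Reagents that add atoms: water, O
Why: Base-mediated epimerisation then saponification: methoxide should equilibrate C1 through the ester enolate to the all-equatorial ester 13 (carboxylate trans to both aryl groups, the thermodynamic isomer), which hydroxide then hydrolyses without touching C2 or C6.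

Step 8
Reactants: 15 dehydrozingerone
Product: 16 (E)-4-[3-methoxy-4-(methoxymethoxy)phenyl]but-3-en-2-one
Conditions: MOMCl, iPr2NEt, CH2Cl2, 0 °C → rt
Reagents that add atoms: chloromethyl methyl ether, COCCl
Why: O-alkylation of the phenol (MOM ether formation) removes the acidic proton that would otherwise consume base and compete as an O-nucleophile in step 9.

Step 9
Reactants: 14 (1R,2R,6S)-2-(3,4-dimethoxyphenyl)-6-[3-methoxy-4-(methoxymethoxy)phenyl]cyclohex-3-ene-1-carboxylic acid; 16 (E)-4-[3-methoxy-4-(methoxymethoxy)phenyl]but-3-en-2-one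
Product: 19 (2Z,4E)-1-[(1R,2R,6S)-2-(3,4-dimethoxyphenyl)-6-[3-methoxy-4-(methoxymethoxy)phenyl]cyclohex-3-en-1-yl]-3-hydroxy-5-[3-methoxy-4-(methoxymethoxy)phenyl]penta-2,4-dien-1-one, via acid chloride 17 (not isolated), via lithium dienolate 18 (not isolated)
Conditions: 14, 1-chloro-N,N,2-trimethylprop-1-en-1-amine, CH2Cl2, 0 °C → rt; 16 (2.1 equiv), LiN(SiMe3)2 (2.1 equiv), THF, −78 °C; then 17, −78 → 0 °C; aq. NH4Cl
Reagents that add atoms: none
Why: Crossed Claisen-type C-acylation of a ketone lithium enolate by an acid chloride made under neutral conditions: the kinetic dienolate 18 should attack 17 at carbon, and a second equivalent of 18 deprotonates the β-diketone, which shields the product and C1 from further base chemistry.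

Step 10
Reactants: 19 (2Z,4E)-1-[(1R,2R,6S)-2-(3,4-dimethoxyphenyl)-6-[3-methoxy-4-(methoxymethoxy)phenyl]cyclohex-3-en-1-yl]-3-hydroxy-5-[3-methoxy-4-(methoxymethoxy)phenyl]penta-2,4-dien-1-one
Product: 20 (2Z,4E)-1-[(1R,2R,6S)-2-(3,4-dimethoxyphenyl)-6-(4-hydroxy-3-methoxyphenyl)cyclohex-3-en-1-yl]-3-hydroxy-5-(4-hydroxy-3-methoxyphenyl)penta-2,4-dien-1-one (CNP0290899.1)
Conditions: HCl (2 M in MeOH), 25–40 °C
Reagents that add atoms: none
Why: Acid-catalysed acetal cleavage (transacetalisation of both MOM ethers to dimethoxymethane) should free the two phenols, while the enolised β-diketone, the ring alkene and the three stereocentres are inert to dilute acid.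

Compound list
1 | coniferaldehyde, (E)-3-(4-hydroxy-3-methoxyphenyl)prop-2-enal | COc1cc(/C=C/C=O)ccc1O | starting material
2 | (E)-3-[3-methoxy-4-(methoxymethoxy)phenyl]prop-2-enal | COCOc1ccc(/C=C/C=O)cc1OC | intermediate
3 | dimethyl malonate | COC(=O)CC(=O)OC | starting material
4 | dimethyl 2-[(1S)-1-[3-methoxy-4-(methoxymethoxy)phenyl]-3-oxopropyl]propanedioate | COC(=O)C(C(=O)OC)[C@@H](c1ccc(OCOC)c(OC)c1)CC=O | intermediate
5 | (E)-3,4-dimethoxycinnamic acid | COc1ccc(/C=C/C(O)=O)cc1OC | starting material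
6 | (E)-4-(2-bromoethenyl)-1,2-dimethoxybenzene | COc1ccc(/C=C/Br)cc1OC | intermediate
7 | (E)-[2-(3,4-dimethoxyphenyl)ethenyl]triphenylphosphonium bromide | COc1ccc(/C=C/[P+](c2ccccc2)(c2ccccc2)c2ccccc2)cc1OC.[Br-] | intermediate
8 | sodium enolate of 4 (carbanion at the malonate carbon C1) | [Na+].COC(=O)[C-](C(=O)OC)[C@@H](c1ccc(OCOC)c(OC)c1)CC=O | intermediate
9 | phosphonium ylide: the C1–C6 adduct of 8 and 7, with the ylide carbon C5 next to the ring C methine and the aldehyde still free | COC(=O)C(C(=O)OC)([C@@H](c1ccc(OCOC)c(OC)c1)CC=O)[C@@H]([CH-][P+](c1ccccc1)(c1ccccc1)c1ccccc1)c1ccc(OC)c(OC)c1 | intermediate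
10 | oxaphosphetane cis-fused to ring A at C4–C5 (the two fusion centres are left undefined because both are lost on cycloreversion) | COC(=O)C1(C(=O)OC)[C@@H](c2ccc(OCOC)c(OC)c2)CC3OP(c4ccccc4)(c4ccccc4)(c4ccccc4)C3[C@H]1c1ccc(OC)c(OC)c1 | intermediate
11 | dimethyl (2S,6R)-2-(3,4-dimethoxyphenyl)-6-[3-methoxy-4-(methoxymethoxy)phenyl]cyclohex-3-ene-1,1-dicarboxylate (aryl groups cis) | COC(=O)C1(C(=O)OC)[C@@H](c2ccc(OCOC)c(OC)c2)CC=C[C@H]1c1ccc(OC)c(OC)c1 | intermediate
12 | methyl (1RS,2R,6S)-2-(3,4-dimethoxyphenyl)-6-[3-methoxy-4-(methoxymethoxy)phenyl]cyclohex-3-ene-1-carboxylate (C1 epimers) | COC(=O)C1[C@@H](c2ccc(OCOC)c(OC)c2)CC=C[C@H]1c1ccc(OC)c(OC)c1 | intermediate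
13 | methyl (1R,2R,6S)-2-(3,4-dimethoxyphenyl)-6-[3-methoxy-4-(methoxymethoxy)phenyl]cyclohex-3-ene-1-carboxylate (all-trans) | COC(=O)[C@@H]1[C@@H](c2ccc(OCOC)c(OC)c2)CC=C[C@H]1c1ccc(OC)c(OC)c1 | intermediate
14 | (1R,2R,6S)-2-(3,4-dimethoxyphenyl)-6-[3-methoxy-4-(methoxymethoxy)phenyl]cyclohex-3-ene-1-carboxylic acid (all-trans) | OC(=O)[C@@H]1[C@@H](c2ccc(OCOC)c(OC)c2)CC=C[C@H]1c1ccc(OC)c(OC)c1 | intermediate
15 | dehydrozingerone, (E)-4-(4-hydroxy-3-methoxyphenyl)but-3-en-2-one | COc1cc(/C=C/C(C)=O)ccc1O | starting material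
16 | (E)-4-[3-methoxy-4-(methoxymethoxy)phenyl]but-3-en-2-one | COCOc1ccc(/C=C/C(C)=O)cc1OC | intermediate
17 | (1R,2R,6S)-2-(3,4-dimethoxyphenyl)-6-[3-methoxy-4-(methoxymethoxy)phenyl]cyclohex-3-ene-1-carbonyl chloride | ClC(=O)[C@@H]1[C@@H](c2ccc(OCOC)c(OC)c2)CC=C[C@H]1c1ccc(OC)c(OC)c1 | intermediate
18 | lithium (3E)-4-[3-methoxy-4-(methoxymethoxy)phenyl]buta-1,3-dien-2-olate (kinetic enolate of 16) | [Li+].[O-]C(=C)/C=C/c1ccc(OCOC)c(OC)c1 | intermediate
19 | (2Z,4E)-1-[(1R,2R,6S)-2-(3,4-dimethoxyphenyl)-6-[3-methoxy-4-(methoxymethoxy)phenyl]cyclohex-3-en-1-yl]-3-hydroxy-5-[3-methoxy-4-(methoxymethoxy)phenyl]penta-2,4-dien-1-one (bis-MOM ether of the target) | COCOc1ccc(/C=C/C(O)=C/C(=O)[C@@H]2[C@@H](c3ccc(OCOC)c(OC)c3)CC=C[C@H]2c2ccc(OC)c(OC)c2)cc1OC | intermediate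
20 | (2Z,4E)-1-[(1R,2R,6S)-2-(3,4-dimethoxyphenyl)-6-(4-hydroxy-3-methoxyphenyl)cyclohex-3-en-1-yl]-3-hydroxy-5-(4-hydroxy-3-methoxyphenyl)penta-2,4-dien-1-one, CNP0290899.1 | COc1cc(/C=C/C(O)=C/C(=O)[C@@H]2[C@@H](c3ccc(O)c(OC)c3)CC=C[C@H]2c2ccc(OC)c(OC)c2)ccc1O | target

Total step count: 10. Longest linear sequence: 7 steps (steps 1, 2, 5, 6, 7, 9 and 10).

Steps most likely to fail

1. Step 5 (Proposed new method). The fully substituted malonate carbanion may add too slowly to the donor-deactivated styrylphosphonium salt, so that retro-Michael fragmentation or racemisation of the aldehyde partner wins. The addition may also show poor facial selectivity at C6. The fallback uses known reaction types and puts C6 under catalyst control. It sets out from 4, which is methylenated by Wittig reaction (Ph3P=CH2, THF, −78 °C) to dimethyl 2-[(1S)-1-[3-methoxy-4-(methoxymethoxy)phenyl]but-3-en-1-yl]propanedioate F1. Commercial (E)-3-(3,4-dimethoxyphenyl)prop-2-en-1-ol is converted with methyl chloroformate and pyridine into methyl (2E)-3-(3,4-dimethoxyphenyl)prop-2-en-1-yl carbonate F2. Iridium-catalysed branched-selective allylic alkylation of the sodium enolate of F1 with F2 ([Ir(cod)Cl]2, chiral phosphoramidite ligand, THF; ligand enantiomer chosen for the required C6 configuration) should give dimethyl 2-[(1S)-1-(3,4-dimethoxyphenyl)prop-2-en-1-yl]-2-[(1R)-1-[3-methoxy-4-(methoxymethoxy)phenyl]but-3-en-1-yl]propanedioate F3. Ring-closing metathesis with the second-generation Grubbs catalyst (CH2Cl2, 40 °C) then forms C4=C5 and comes back to the route at 11.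

2. Step 9. The flanked acyl chloride may be attacked slowly, which would open the way to O-acylation of the dienolate and to loss of configuration at C1 through ketene formation. The fallback replaces acylation by aldol addition and oxidation. It sets out from 14, which LiAlH4 (THF, 0 °C) reduces to [(1R,2R,6S)-2-(3,4-dimethoxyphenyl)-6-[3-methoxy-4-(methoxymethoxy)phenyl]cyclohex-3-en-1-yl]methanol F4. Dess–Martin periodinane oxidises this to (1R,2R,6S)-2-(3,4-dimethoxyphenyl)-6-[3-methoxy-4-(methoxymethoxy)phenyl]cyclohex-3-ene-1-carbaldehyde F5. Aldol addition of dienolate 18 at −78 °C should give (1E)-5-hydroxy-5-[(1R,2R,6S)-2-(3,4-dimethoxyphenyl)-6-[3-methoxy-4-(methoxymethoxy)phenyl]cyclohex-3-en-1-yl]-1-[3-methoxy-4-(methoxymethoxy)phenyl]pent-1-en-3-one F6 (carbinol epimers). A second Dess–Martin oxidation of the β-hydroxy ketone comes back to the route at 19.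

3. Step 6. Hot chloride may cleave aryl methyl or MOM ethers, or dealkylation may stall at the congested geminal diester. The fallback separates ester cleavage from decarboxylation. It sets out from 11, which is mono-saponified (KOH, 1.1 equiv, aqueous MeOH) to (1RS,2S,6R)-2-(3,4-dimethoxyphenyl)-1-(methoxycarbonyl)-6-[3-methoxy-4-(methoxymethoxy)phenyl]cyclohex-3-ene-1-carboxylic acid F7. Thermal decarboxylation of this malonic half-ester (toluene or DMSO, 110–130 °C) comes back to the route at 12.

Further compounds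
F1 | step 5 | dimethyl 2-[(1S)-1-[3-methoxy-4-(methoxymethoxy)phenyl]but-3-en-1-yl]propanedioate | COC(=O)C(C(=O)OC)[C@@H](c1ccc(OCOC)c(OC)c1)CC=C
F2 | step 5 | methyl (2E)-3-(3,4-dimethoxyphenyl)prop-2-en-1-yl carbonate | COC(=O)OC/C=C/c1ccc(OC)c(OC)c1
F3 | step 5 | dimethyl 2-[(1S)-1-(3,4-dimethoxyphenyl)prop-2-en-1-yl]-2-[(1R)-1-[3-methoxy-4-(methoxymethoxy)phenyl]but-3-en-1-yl]propanedioate | COC(=O)C(C(=O)OC)([C@@H](c1ccc(OCOC)c(OC)c1)CC=C)[C@@H](C=C)c1ccc(OC)c(OC)c1
F4 | step 9 | [(1R,2R,6S)-2-(3,4-dimethoxyphenyl)-6-[3-methoxy-4-(methoxymethoxy)phenyl]cyclohex-3-en-1-yl]methanol | OC[C@@H]1[C@@H](c2ccc(OCOC)c(OC)c2)CC=C[C@H]1c1ccc(OC)c(OC)c1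
F5 | step 9 | (1R,2R,6S)-2-(3,4-dimethoxyphenyl)-6-[3-methoxy-4-(methoxymethoxy)phenyl]cyclohex-3-ene-1-carbaldehyde | O=C[C@@H]1[C@@H](c2ccc(OCOC)c(OC)c2)CC=C[C@H]1c1ccc(OC)c(OC)c1
F6 | step 9 | (1E)-5-hydroxy-5-[(1R,2R,6S)-2-(3,4-dimethoxyphenyl)-6-[3-methoxy-4-(methoxymethoxy)phenyl]cyclohex-3-en-1-yl]-1-[3-methoxy-4-(methoxymethoxy)phenyl]pent-1-en-3-one (carbinol epimers) | COCOc1ccc(/C=C/C(=O)CC(O)[C@@H]2[C@@H](c3ccc(OCOC)c(OC)c3)CC=C[C@H]2c2ccc(OC)c(OC)c2)cc1OC
F7 | step 6 | (1RS,2S,6R)-2-(3,4-dimethoxyphenyl)-1-(methoxycarbonyl)-6-[3-methoxy-4-(methoxymethoxy)phenyl]cyclohex-3-ene-1-carboxylic acid | COC(=O)C1(C(O)=O)[C@@H](c2ccc(OCOC)c(OC)c2)CC=C[C@H]1c1ccc(OC)c(OC)c1
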